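The slow creep of the last readings is what you have to judge here: how far does it carry the east flask, followed so far, up to 10 min?

| setting | east | south | flask |
|---|---|---|---|
| starting material | 5 mM (in portions, 2) | 3.4 mM (in portions, 2) | 5.0 mM (in portions, 2) |
| partner | 25 mM | 25 mM | 25.0 mM |
| free catalyst | 0.75 mM | 0.75 mM | 0.75 mM |
| remark | the very flask that is asked about, followed so far; portions every 20 s | run made earlier; portions every 20 s | the portions of starting material follow each other after 20 s, the first at the start |
| time |  |  | 10 min |

| run | time / min | target / % | catalyst intermediate B / % | starting material / % |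
|---|---|---|---|---|
| east | 0.333 | 5.3 | 1.6 | 39.9 |
| east | 0.500 | 8.0 | 2.3 | 86.0 |
| east | 0.667 | 9.3 | 3.5 | 82.2 |
| east | 1.00 | 9.8 | 4.1 | 78.9 |
| east | 1.50 | 7.4 | 4.9 | 76.3 |
| east | 2.50 | 3.4 | 5.6 | 74.5 |
| east | 4.00 | 1.1 | 6.1 | 74.8 |
| south | 0.200 | 3.4 | 1.8 | 43.0 |
| south | 0.667 | 9.3 | 3.7 | 81.1 |
| south | 1.00 | 10.2 | 5.3 | 77.0 |
| south | 1.50 | 8.3 | 6.0 | 73.0 |
| south | 2.50 | 3.7 | 7.0 | 72.1 |
| south | 3.00 | 3.1 | 6.9 | 71.8 |
| south | 4.00 | 1.6 | 7.0 | 71.1 |

(each reading ± 0.3 percentage points)

1. target present at 10 min, in percent of the starting material charged
2. catalyst intermediate B present at 10 min, in percent of the starting material charged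

- the analysis behind the earlier runs scatters by 0.3 percentage points, standard deviation

First, is east still using starting material? It reads 74.5% at 2.50 min and 74.8% at 4.00 min, a difference of 0.3 percentage points against a scatter of 0.3 points, so you may treat its use as stopped, with 25.2% of the charge taken up.

Second, how much of that stays on catalyst intermediate B? Call catalyst intermediate B divided by starting material used the holding ratio: east reads 0.242 at 4.00 min, and south, with its smaller charge, reads 0.242.

Third, does the answer hold when put back in? South's ratio on east's use gives 6.10%. A second round, with east's starting-material reading at 2.50 min, gives 6.18%, a shift below the scatter, so I commit to about 6.10% for east. The target I hold near or under its falling reading of 1.1%.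

The forecast gives 0.1% target (0% to 0.5%) and 6.4% catalyst intermediate B (5.9% to 7%), “with no visible decay of B”.

The flask gives 1.14% target and 5.94% catalyst intermediate B at 10 min.

    starting material + free catalyst → catalyst intermediate A (k = 29.2 /M/s)
    catalyst intermediate A ⇌ catalyst intermediate B (K = 6.40, k = 0.248 /s)
    partner + catalyst intermediate B → catalyst intermediate C (k = 17.6 /M/s)
    catalyst intermediate C → free catalyst + target (k = 2.71 /s)
    2 free catalyst → spent catalyst (k = 55.1 /M/s)
    partner → decomposed reagent (k = 0.0445 /s)
    target ⇌ isomer of the product (K = 15.0, k = 0.0165 /s)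

Partner's decomposition had done half of its turnover up to 10 min by 0.248 min, sooner than the 0.53 min half-life of starting material by its step with free catalyst alone, with free catalyst held at its charge. By 10 min, [partner], the limiting reagent, stands at 0% of its charge, with 24.1 mM of decomposed reagent, and the holding ratio of this flask is 0.236. A neighbour flask with 0.30 mM free catalyst used 14.4% of its starting material, which at 0.242 means 3.48% catalyst intermediate B; it holds 3.53%.

The readings are simulated on assumed constants.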